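**Strategy.** Labdane numbering is used. The target is a Δ8-decalin in which the oxygenated C6 lies between C5 and C7. Everything rests on cutting C5–C10 and C7–C8 together: C6 becomes a ketone whose two α-carbons are the donors, and C8–C9–C10 becomes an enone (C8 the carbonyl, C10 the β-carbon). One amine-catalysed operation on the acyclic triketo ester 12 then performs an intramolecular Michael addition (C5 to C10: ring A and the quaternary C10) and an aldol condensation (C7 to C8: ring B). The dienolate of the resulting enone is oxygenated at C7, and the hindered C6 ketone is reduced from its open α face.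

Key step: step 6

Assumption: β means the face of the C10 methyl group; the quinine-derived amine is assumed to give the natural 10β-methyl series, and its quinidine-derived pseudoenantiomer replaces it unchanged if the sense of induction is the opposite.

**Step 1**
Reactants: 1 5-chloropentan-2-one; 2 prop-1-yn-1-ylmagnesium bromide
Product: 3 [(7-chloro-4-methylhept-2-yn-4-yl)oxy]trimethylsilane (racemic)
Conditions: THF, −78 to 0 °C; then Me3SiCl, Et3N, DMAP (cat.), 0 °C to rt
Reagents that add atoms: chlorotrimethylsilane C[Si](C)(C)Cl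
Why: 1,2-addition of the alkynyl Grignard reagent to the methyl ketone, then silylation of the magnesium alkoxide so that it cannot later close a tetrahydrofuran onto the chloride; the carbinol centre is racemic and is destroyed in step 3.

**Step 2**
Reactants: 3 [(7-chloro-4-methylhept-2-yn-4-yl)oxy]trimethylsilane; 4 4-methylpent-3-en-2-one (mesityl oxide)
Product: 7 8-hydroxy-4,4,8-trimethylundec-9-yn-2-one (racemic), via Grignard reagent 5 (not isolated), via silyl ether ketone 6 (not isolated)
Conditions: Mg, THF, reflux; CuBr·SMe2 (10 mol %), 4, −30 °C; 1 M HCl, THF, rt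
Reagents that add atoms: none
Why: copper-catalysed conjugate addition of the primary Grignard reagent to mesityl oxide should build the C4 gem-dimethyl quaternary carbon together with the C5–C7 acetonyl unit, and the acidic work-up cleaves the trimethylsilyl ether; no new stereocentre.

**Step 3**
Reactants: 7 8-hydroxy-4,4,8-trimethylundec-9-yn-2-one
Product: 8 3-iodo-4,8,8-trimethylundec-3-ene-2,10-dione (E/Z mixture)
Conditions: Ph3PAuNTf2 (2 mol %), MoO2(acac)2 (1 mol %), N-iodosuccinimide, CH2Cl2, rt
Reagents that add atoms: N-iodosuccinimide O=C1CCC(=O)N1I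
Why: Meyer–Schuster rearrangement of the tertiary propargylic alcohol with interception of the vinyl–gold intermediate by the iodonium source should give the α-iodo enone directly; the alkene geometry is inconsequential because C10 becomes sp3 in step 6.

**Step 4**
Reactants: 9 methyl but-2-ynoate
Product: 10 methyl (2E)-3-methylpenta-2,4-dienoate
Conditions: CH2=CHMgBr, CuI (copper iodide, 1.1 equiv), THF, −78 °C; then 9; NH4Cl (aq), −78 °C
Reagents that add atoms: vinylmagnesium bromide C=C[Mg]Br
Why: syn-carbocupration of the ynoate by vinylcopper and protonation with retention place the vinyl group trans to the ester, which fixes the later 13E geometry.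

**Step 5**
Reactants: 10 methyl (2E)-3-methylpenta-2,4-dienoate; 8 3-iodo-4,8,8-trimethylundec-3-ene-2,10-dione
Product: 12 methyl (2E)-6-acetyl-3,7,11,11-tetramethyl-13-oxotetradeca-2,6-dienoate (C6=C7 geometry undefined), via alkylborane 11 (not isolated)
Conditions: 9-BBN-H, THF, 0 °C to rt; then 8, PdCl2(dppf) (5 mol %), AsPh3, Cs2CO3, DMF/H2O, rt
Reagents that add atoms: none
Why: anti-Markovnikov hydroboration of the terminal vinyl group followed by B-alkyl Suzuki–Miyaura coupling with the α-iodo enone joins C9 to C11 and completes the carbon skeleton; ketones and ester are tolerated and no stereocentre is formed.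

**Step 6**
Reactants: 12 methyl (2E)-6-acetyl-3,7,11,11-tetramethyl-13-oxotetradeca-2,6-dienoate
Product: 15 methyl (13E)-6-oxolabda-7,13-dien-15-oate (5α-H, 9α-H, 10β-methyl), via Michael adduct 13 (not isolated), via aldol adduct 14 (not isolated)
Conditions: 9-amino-9-deoxy-epi-quinine (20 mol %), 2-fluorobenzoic acid (40 mol %), toluene, 50 °C
Reagents that add atoms: none
Why: The primary amine condenses reversibly with both methyl ketones, so the C8 enone is activated as its iminium ion while the C6 ketone supplies the C5 enamine; 6-exo-trig Michael addition forms C5–C10, ring A and the quaternary C10, and after hydrolysis at C8 the C7 enamine of the same ketone adds to the C8 carbonyl (6-exo-trig aldol) and water is lost, forming C7–C8 (as the enone double bond) and ring B. The closest known reaction type is the amine-catalysed Robinson annulation (intramolecular Michael addition, then aldol condensation), combined with iminium activation of β,β-disubstituted enones by cinchona-derived primary amines, which is precedented for building quaternary β-carbons. C10 is set by the catalyst, which screens one face of the iminium ion in a chair-like transition state whose forming ring is ring A; C5 is then set thermodynamically by enolisation of the C6 ketone to the trans ring fusion, and C9 equilibrates to the equatorial side chain and ceases to be a stereocentre in step 8. The step needs enantioface selection at C10, Michael addition through C5 and not C7 (a six- against an eight-membered ring), and the aldol pairing C7 to C8 and not C8-methyl to C6. The last should be secured because the C6 carbonyl is the most hindered site (its α-carbon C5 lies between the quaternary C4 and C10) and so serves only as donor, and because dehydration makes the sequence irreversible.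

**Step 7**
Reactants: 15 methyl (13E)-6-oxolabda-7,13-dien-15-oate
Product: 16 (13E)-6-oxolabda-7,13-dien-15-oic acid
Conditions: LiOH, THF/MeOH/H2O, rt; then 1 M HCl
Reagents that add atoms: lithium hydroxide [Li+].[OH-]
Why: saponification of the methyl ester; the base should also complete equilibration of C5 to the trans-fused isomer, and the later carboxylate shields the side-chain enoate from γ-deprotonation in step 8.

**Step 8**
Reactants: 16 (13E)-6-oxolabda-7,13-dien-15-oic acid
Product: 19 (13E)-7α-(3-methylbutanoyloxy)-6-oxolabda-8,13-dien-15-oic acid, via dienolate 17 (not isolated), via 7-alkoxide 18 (not isolated)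
Conditions: KN(SiMe3)2 (2.1 equiv), THF, −78 to 0 °C; 2-(phenylsulfonyl)-3-phenyloxaziridine, −78 °C; (CH3)2CHCH2COCl, −78 to 0 °C; NaHCO3 (aq), then HCl
Reagents that add atoms: 2-(phenylsulfonyl)-3-phenyloxaziridine O=S(=O)(c1ccccc1)N1OC1c1ccccc1; 3-methylbutanoyl chloride CC(C)CC(Cl)=O
Why: γ-deprotonation at C9 gives the linear dienolate, which the N-sulfonyloxaziridine should oxidise at its α-carbon C7 from the α face (axial attack; the β face is screened by the 4β- and 10β-methyl groups), moving the double bond to C8–C9; the 7α-alkoxide is acylated in the same flask before the α-ketol can isomerise (enolate α-hydroxylation, then O-acylation; the mixed anhydride at C15 is cleaved in the bicarbonate work-up).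

**Step 9**
Reactants: 19 (13E)-7α-(3-methylbutanoyloxy)-6-oxolabda-8,13-dien-15-oic acid
Product: 20 (13E)-6β-hydroxy-7α-(3-methylbutanoyloxy)labda-8,13-dien-15-oic acid
Conditions: NaBH4, CeCl3·7H2O, MeOH, −40 °C
Reagents that add atoms: none
Why: Luche-type reduction in which hydride should reach the C6 carbonyl from the α face, the β face being blocked by the syn-axial 4β- and 10β-methyl groups, to give the axial 6β-alcohol; its trans-diaxial relation to the 7α-ester rules out acyl migration.

**Step 10**
Reactants: 20 (13E)-6β-hydroxy-7α-(3-methylbutanoyloxy)labda-8,13-dien-15-oic acid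
Product: 21 (5S,6S,7S,10S,13E)-6-acetoxy-7-(3-methylbutanoyloxy)labda-8,13-dien-15-oic acid (target)
Conditions: Ac2O, DMAP, pyridine, 50 °C; then H2O, THF
Reagents that add atoms: acetic anhydride CC(=O)OC(C)=O
Why: DMAP-catalysed acetylation of the hindered axial 6β-hydroxyl; the mixed anhydride formed at C15 is hydrolysed in the aqueous work-up and no stereocentre is touched.

**Compound list**
1 | 5-chloropentan-2-one | CC(=O)CCCCl | starting material
2 | prop-1-yn-1-ylmagnesium bromide | CC#C[Mg]Br | starting material
3 | [(7-chloro-4-methylhept-2-yn-4-yl)oxy]trimethylsilane (racemic) | CC#CC(C)(O[Si](C)(C)C)CCCCl | intermediate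
4 | 4-methylpent-3-en-2-one (mesityl oxide) | CC(=O)C=C(C)C | starting material
5 | chlorido{4-methyl-4-[(trimethylsilyl)oxy]hept-5-yn-1-yl}magnesium | CC#CC(C)(O[Si](C)(C)C)CCC[Mg]Cl | intermediate
6 | 4,4,8-trimethyl-8-[(trimethylsilyl)oxy]undec-9-yn-2-one | CC(=O)CC(C)(C)CCCC(C)(O[Si](C)(C)C)C#CC | intermediate
7 | 8-hydroxy-4,4,8-trimethylundec-9-yn-2-one (racemic) | CC(=O)CC(C)(C)CCCC(C)(O)C#CC | intermediate
8 | 3-iodo-4,8,8-trimethylundec-3-ene-2,10-dione (E/Z) | CC(=O)CC(C)(C)CCCC(C)=C(I)C(C)=O | intermediate
9 | methyl but-2-ynoate | CC#CC(=O)OC | starting material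
10 | methyl (2E)-3-methylpenta-2,4-dienoate | C=C/C(C)=C/C(=O)OC | intermediate
11 | methyl (2E)-5-(9-borabicyclo[3.3.1]nonan-9-yl)-3-methylpent-2-enoate | B1(CC/C(C)=C/C(=O)OC)C2CCCC1CCC2 | intermediate
12 | methyl (2E)-6-acetyl-3,7,11,11-tetramethyl-13-oxotetradeca-2,6-dienoate (C6=C7 geometry undefined) | CC(=O)CC(C)(C)CCCC(C)=C(CC/C(C)=C/C(=O)OC)C(C)=O | intermediate
13 | methyl (2E)-6-(2-acetyl-1,3,3-trimethylcyclohexyl)-3-methyl-7-oxooct-2-enoate (ring substituents trans; C6 epimers) | CC(=O)[C@H]1C(C)(C)CCC[C@]1(C)C(CC/C(C)=C/C(=O)OC)C(C)=O | intermediate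
14 | methyl (13E)-8-hydroxy-6-oxolabd-13-en-15-oate (C8 and C9 epimers) | O=C1CC(C)(O)C(CC/C(C)=C/C(=O)OC)[C@@]2(C)CCCC(C)(C)[C@H]12 | intermediate
15 | methyl (13E)-6-oxolabda-7,13-dien-15-oate (5α-H, 9α-H, 10β-methyl) | O=C1C=C(C)[C@H](CC/C(C)=C/C(=O)OC)[C@@]2(C)CCCC(C)(C)[C@H]12 | intermediate
16 | (13E)-6-oxolabda-7,13-dien-15-oic acid | O=C1C=C(C)[C@H](CC/C(C)=C/C(=O)O)[C@@]2(C)CCCC(C)(C)[C@H]12 | intermediate
17 | dipotassium (13E)-6-oxidolabda-6,8,13-trien-15-oate | [K+].[K+].[O-]C1=CC(C)=C(CC/C(C)=C/C(=O)[O-])[C@@]2(C)CCCC(C)(C)[C@H]12 | intermediate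
18 | dipotassium (13E)-7α-oxido-6-oxolabda-8,13-dien-15-oate | [K+].[K+].O=C1[C@@H]([O-])C(C)=C(CC/C(C)=C/C(=O)[O-])[C@@]2(C)CCCC(C)(C)[C@H]12 | intermediate
19 | (13E)-7α-(3-methylbutanoyloxy)-6-oxolabda-8,13-dien-15-oic acid | O=C1[C@@H](OC(=O)CC(C)C)C(C)=C(CC/C(C)=C/C(=O)O)[C@@]2(C)CCCC(C)(C)[C@H]12 | intermediate
20 | (13E)-6β-hydroxy-7α-(3-methylbutanoyloxy)labda-8,13-dien-15-oic acid | O[C@@H]1[C@@H](OC(=O)CC(C)C)C(C)=C(CC/C(C)=C/C(=O)O)[C@@]2(C)CCCC(C)(C)[C@H]12 | intermediate
21 | (5S,6S,7S,10S,13E)-6-acetoxy-7-(3-methylbutanoyloxy)labda-8,13-dien-15-oic acid | CC(=O)O[C@@H]1[C@@H](OC(=O)CC(C)C)C(C)=C(CC/C(C)=C/C(=O)O)[C@@]2(C)CCCC(C)(C)[C@H]12 | target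

**Step count.** 10 steps in total. The longest linear sequence is 9 steps (1, 2, 3, 5, 6, 7, 8, 9, 10); step 4 is a one-step side branch.

**Steps most likely to fail**

1. Step 6. Conjugate addition to the tetrasubstituted, twisted enone may be so slow that an uncatalysed racemic cyclisation or the reversed aldol pairing takes over. The fallback leaves the side chain off the acceptor; it sets out from 7 and returns at 15. Compound 7 is rearranged without the iodine source (Ph3PAuNTf2, MoO2(acac)2, CH2Cl2; Meyer–Schuster) to 4,8,8-trimethylundec-3-ene-2,10-dione F1. Its trisubstituted enone is cyclised under the amine catalysis of step 6 to the trans-fused (4aR,8aS)-3,4a,8,8-tetramethyl-4,4a,5,6,7,8-hexahydronaphthalen-1(8aH)-one F2. Mannich methylenation at the γ-carbon (paraformaldehyde, Me2NH·HCl, isoamyl alcohol, reflux) should give the linear dienone (4aS,8aS)-3,4a,8,8-tetramethyl-4-methylidene-4,4a,5,6,7,8-hexahydronaphthalen-1(8aH)-one F3. A vinylogous Mukaiyama–Michael addition of [(1-methoxy-3-methylbuta-1,3-dien-1-yl)oxy]trimethylsilane F4 (from methyl 3-methylbut-2-enoate, LiN(i-Pr)2, Me3SiCl) to the exocyclic methylene (BF3·OEt2, CH2Cl2, −78 °C) attaches C12–C15 and gives 15, together with its Δ8 isomer, which leads to the same dienolate 17.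

2. Step 8. Oxygen transfer may go to the γ-carbon C9 or to C5, or the α-ketol may isomerise under base before it is capped. The fallback sets out from 16 and returns at 19. Soft enolisation (t-BuMe2SiOTf, Et3N, CH2Cl2) should give tert-butyldimethylsilyl (13E)-6-(tert-butyldimethylsilyloxy)labda-6,8,13-trien-15-oate F5. Catalytic OsO4 with N-methylmorpholine N-oxide should dihydroxylate the electron-rich, less hindered C6–C7 enol-ether bond from the α face and spare the tetrasubstituted C8–C9 bond. Loss of silanol on work-up gives (13E)-7α-hydroxy-6-oxolabda-8,13-dien-15-oic acid F6, which is acylated with 3-methylbutanoyl chloride and pyridine at 0 °C to 19.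

3. Step 5. Transmetalation from boron may be slow at the hindered α-iodo enone, allowing protodeboronation and β-hydride elimination, and the aqueous base may start the cyclisation early. The fallback sets out from 10 (with 8) and returns at 12. The borane 11 made from 10 is cleaved with I2 and NaOMe to methyl (2E)-5-iodo-3-methylpent-2-enoate F7. Zinc insertion (Zn, LiCl, THF) gives [(3E)-5-methoxy-3-methyl-5-oxopent-3-en-1-yl]zinc iodide F8, and a base-free Negishi coupling with 8 (Pd(OAc)2, SPhos, THF, rt) gives 12.

**Further compounds**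
F1 | step 6 | 4,8,8-trimethylundec-3-ene-2,10-dione | CC(=O)C=C(C)CCCC(C)(C)CC(C)=O
F2 | step 6 | (4aR,8aS)-3,4a,8,8-tetramethyl-4,4a,5,6,7,8-hexahydronaphthalen-1(8aH)-one | O=C1C=C(C)C[C@@]2(C)CCCC(C)(C)[C@H]12
F3 | step 6 | (4aS,8aS)-3,4a,8,8-tetramethyl-4-methylidene-4,4a,5,6,7,8-hexahydronaphthalen-1(8aH)-one | O=C1C=C(C)C(=C)[C@@]2(C)CCCC(C)(C)[C@H]12
F4 | step 6 | [(1-methoxy-3-methylbuta-1,3-dien-1-yl)oxy]trimethylsilane | C=C(C)C=C(OC)O[Si](C)(C)C
F5 | step 8 | tert-butyldimethylsilyl (13E)-6-(tert-butyldimethylsilyloxy)labda-6,8,13-trien-15-oate | CC(C)(C)[Si](C)(C)OC1=CC(C)=C(CC/C(C)=C/C(=O)O[Si](C)(C)C(C)(C)C)[C@@]2(C)CCCC(C)(C)[C@H]12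
F6 | step 8 | (13E)-7α-hydroxy-6-oxolabda-8,13-dien-15-oic acid | O=C1[C@@H](O)C(C)=C(CC/C(C)=C/C(=O)O)[C@@]2(C)CCCC(C)(C)[C@H]12
F7 | step 5 | methyl (2E)-5-iodo-3-methylpent-2-enoate | ICC/C(C)=C/C(=O)OC
F8 | step 5 | [(3E)-5-methoxy-3-methyl-5-oxopent-3-en-1-yl]zinc iodide | I[Zn]CC/C(C)=C/C(=O)OC
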